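**Retrosynthetic overview**

1. The 3(2H)-furanone is formed last: transannular hydration, hemiketalisation and dehydration of a macrocyclic 10-hydroxy-1-yn-3-one (a masked 10-hydroxy-1,3-dione), with O10 closing onto C3.
2. The ten-membered carbocycle is closed at C6–C7 by a cation–olefin-type Hosomi–Sakurai reaction: the C7=C11 bond of a butenolide allylsilane attacks the activated C6 aldehyde and silicon is lost from C13 to give the 11(13)-methylene, as in farnesyl → germacrene A.
3. The acyclic chain comes from a C2–C3 acyl–alkyne coupling of a C3–C6 acid (C5 from an asymmetric Morita–Baylis–Hillman reaction) with an alkyne carrying C1, C2 and C7–C14.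
4. In the alkyne piece, C10 comes from Sharpless epoxidation and reductive opening of (Z)-3-methylpent-2-en-4-yn-1-ol; C8 and the 12,8-lactone come from an asymmetric carboalkoxyallylation–lactonisation, followed by allylic bromination and silylation.
5. Ring order: γ-lactone → ten-membered carbocycle → furanone.

Assumption: atom labels C1–C15 follow germacrane numbering of the target (C12 lactone carbonyl, C13 lactone methylene, C14 methyl on C10, C15 methylene on C4).

**Route**

Step 1
Reactants: 1 2,2-dimethoxyacetaldehyde; 2 1,1,1,3,3,3-hexafluoropropan-2-yl acrylate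
Product: 3 1,1,1,3,3,3-hexafluoropropan-2-yl (S)-3-hydroxy-4,4-dimethoxy-2-methylenebutanoate
Conditions: β-isocupreidine (10 mol %), DMF, −55 °C
Reagents that add atoms: none
Why: Enantioselective Morita–Baylis–Hillman reaction: the cinchona catalyst delivers the ammonium enolate to the aldehyde face that gives the (R)-adducts of simple aldehydes, which is (S) here because the acetal carbon outranks the vinyl carbon; this carbinol becomes C5.

Step 2
Reactants: 3 1,1,1,3,3,3-hexafluoropropan-2-yl (S)-3-hydroxy-4,4-dimethoxy-2-methylenebutanoate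
Product: 4 1,1,1,3,3,3-hexafluoropropan-2-yl (S)-3-[(tert-butyldimethylsilyl)oxy]-4,4-dimethoxy-2-methylenebutanoate
Conditions: TBSCl, imidazole, DMF, rt
Reagents that add atoms: tert-butyldimethylsilyl chloride, CC(C)(C)[Si](C)(C)Cl
Why: Silyl ether formation caps O5 so that only O6 is free for acylation later; no stereocenter is touched.

Step 3
Reactants: 4 1,1,1,3,3,3-hexafluoropropan-2-yl (S)-3-[(tert-butyldimethylsilyl)oxy]-4,4-dimethoxy-2-methylenebutanoate
Product: 5 (S)-3-[(tert-butyldimethylsilyl)oxy]-4,4-dimethoxy-2-methylenebutanoic acid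
Conditions: LiOH, THF/H2O, 0 °C; then 1 M HCl to pH 3
Reagents that add atoms: lithium hydroxide (hydroxide oxygen of the acid), [Li+].[OH-]
Why: Saponification of the activated hexafluoroisopropyl ester is fast at 0 °C, so the acetal, the silyl ether and C5 survive.

Step 4
Reactants: 6 (Z)-3-methylpent-2-en-4-yn-1-ol
Product: 7 [(2S,3R)-3-ethynyl-3-methyloxiran-2-yl]methanol
Conditions: Ti(OiPr)4 (10 mol %), L-(+)-diethyl tartrate (12 mol %), tBuOOH, 4 Å sieves, CH2Cl2, −20 °C
Reagents that add atoms: tert-butyl hydroperoxide, CC(C)(C)OO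
Why: Sharpless asymmetric epoxidation: with L-(+)-tartrate the Z-allylic alcohol is epoxidised on the face that gives the (2S,3R)-epoxide (as with nerol), which fixes the quaternary carbon that becomes C10.

Step 5
Reactants: 7 [(2S,3R)-3-ethynyl-3-methyloxiran-2-yl]methanol
Product: 8 (S)-3-methylpent-4-yne-1,3-diol
Conditions: NaAlH2(OCH2CH2OMe)2, THF, −20 → 0 °C
Reagents that add atoms: none
Why: Hydroxyl-directed reductive opening of a 2,3-epoxy alcohol: the alkoxyaluminate delivers hydride to C2 and leaves the C3–O bond intact, so the tertiary carbinol is formed with retention as (S); at this temperature the terminal alkyne is only deprotonated.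

Step 6
Reactants: 8 (S)-3-methylpent-4-yne-1,3-diol
Product: 9 (S)-3-hydroxy-3-methylpent-4-ynal
Conditions: TEMPO (10 mol %), PhI(OAc)2, CH2Cl2, rt
Reagents that add atoms: none
Why: Oxoammonium (TEMPO) oxidation is selective for the primary alcohol; the tertiary propargylic alcohol and C10 are untouched.

Step 7
Reactants: 9 (S)-3-hydroxy-3-methylpent-4-ynal; 10 ethyl 2-(bromomethyl)acrylate
Product: 12 (R)-5-[(S)-2-hydroxy-2-methylbut-3-yn-1-yl]-3-methylenedihydrofuran-2(3H)-one, via hydroxy ester 11 (not isolated)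
Conditions: CrCl2 (10 mol %), chiral 1,8-bis(oxazolinyl)carbazole ligand (11 mol %), iPr2NEt, Mn powder, Me3SiCl, THF, rt; then 1 M HCl; then TsOH (cat.), CH2Cl2
Reagents that add atoms: none
Why: Catalytic asymmetric Nozaki–Hiyama–Kishi 2-(alkoxycarbonyl)allylation followed by acid lactonisation: the chiral chromium complex (ligand enantiomer chosen for the 5R lactone) controls the aldehyde face and sets the carbinol that becomes C8 (R by rule here, same spatial sense as 8S in the target), and the lactonisation parallels the biogenetic 8,12-lactonisation.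

Step 8
Reactants: 12 (R)-5-[(S)-2-hydroxy-2-methylbut-3-yn-1-yl]-3-methylenedihydrofuran-2(3H)-one
Product: 13 (S)-3-(bromomethyl)-5-[(S)-2-hydroxy-2-methylbut-3-yn-1-yl]furan-2(5H)-one
Conditions: NBS, AIBN (cat.), PhCF3, 80 °C
Reagents that add atoms: N-bromosuccinimide, O=C1CCC(=O)N1Br
Why: Wohl–Ziegler bromination: hydrogen abstraction from the allylic ring CH2 (C7) gives an allyl radical that takes bromine at the exocyclic terminus C13, giving the conjugated butenolide; C8 and C10 are not involved.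

Step 9
Reactants: 13 (S)-3-(bromomethyl)-5-[(S)-2-hydroxy-2-methylbut-3-yn-1-yl]furan-2(5H)-one
Product: 14 (S)-5-[(S)-2-hydroxy-2-methylbut-3-yn-1-yl]-3-[(trimethylsilyl)methyl]furan-2(5H)-one
Conditions: Me3SiSiMe3, Pd(PPh3)4 (5 mol %), THF, 60 °C
Reagents that add atoms: hexamethyldisilane, C[Si](C)(C)[Si](C)(C)C
Why: Palladium-catalysed allylic silylation: oxidative addition gives a π-allyl complex of divalent palladium that takes the silyl group from the disilane at its unhindered CH2 terminus; the allylsilane is the latent C7 nucleophile and, unlike the bromide, tolerates the coupling conditions.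

Step 10
Reactants: 5 (S)-3-[(tert-butyldimethylsilyl)oxy]-4,4-dimethoxy-2-methylenebutanoic acid; 14 (S)-5-[(S)-2-hydroxy-2-methylbut-3-yn-1-yl]-3-[(trimethylsilyl)methyl]furan-2(5H)-one
Product: 16 (S)-5-{(2S,7S)-7-[(tert-butyldimethylsilyl)oxy]-2-hydroxy-8,8-dimethoxy-2-methyl-6-methylene-5-oxooct-3-yn-1-yl}-3-[(trimethylsilyl)methyl]furan-2(5H)-one, via acid chloride 15 (not isolated)
Conditions: 5, 1-chloro-N,N,2-trimethylprop-1-en-1-amine, CH2Cl2, 0 °C; then 14, PdCl2(PPh3)2 (2 mol %), CuI (4 mol %), Et3N, THF, rt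
Reagents that add atoms: none
Why: Neutral acid chloride formation and Sonogashira-type acylation of the terminal alkyne (copper acetylide to acylpalladium) join C2 to C3 as the ynone, a dehydrated form of the biogenetic 10-hydroxy-1,3-dione; no stereocenter is touched.

Step 11
Reactants: 16 (S)-5-{(2S,7S)-7-[(tert-butyldimethylsilyl)oxy]-2-hydroxy-8,8-dimethoxy-2-methyl-6-methylene-5-oxooct-3-yn-1-yl}-3-[(trimethylsilyl)methyl]furan-2(5H)-one
Product: 17 (S)-5-{(2S,7S)-7-[(tert-butyldimethylsilyl)oxy]-2-hydroxy-2-methyl-6-methylene-5,8-dioxooct-3-yn-1-yl}-3-[(trimethylsilyl)methyl]furan-2(5H)-one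
Conditions: CF3CO2H/H2O (9:1), CHCl3, 0 °C
Reagents that add atoms: water, O
Why: Acid hydrolysis of the dimethyl acetal frees the C6 aldehyde; the short cold exposure spares the silyl ether, the electron-poor allylsilane and the α-stereocenter C5.

Step 12
Reactants: 17 (S)-5-{(2S,7S)-7-[(tert-butyldimethylsilyl)oxy]-2-hydroxy-2-methyl-6-methylene-5,8-dioxooct-3-yn-1-yl}-3-[(trimethylsilyl)methyl]furan-2(5H)-one
Product: 18 (5S,6R,7S,8S,10S)-5-[(tert-butyldimethylsilyl)oxy]-6,10-dihydroxy-3-oxogermacra-4(15),11(13)-dien-1-yn-12,8-olide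
Conditions: BF3·OEt2, CH2Cl2 (1 mM, slow addition), −78 → −40 °C
Reagents that add atoms: none
Why: Proposed new method: intramolecular Hosomi–Sakurai reaction in which the BF3-activated C6 aldehyde is attacked by C7 of the butenolide allylsilane and Me3Si+ is lost from C13 to give the 11(13)-methylene, a silicon version of the farnesyl-to-germacrenyl cation–olefin closure; attack anti to C9 on the butenolide sets C7, Felkin–Anh addition anti to the C5 silyloxy group and the open antiperiplanar transition state (syn topicity) set C6, and the closest known reactions are Lewis-acid cyclisations of ω-formyl 2-(trimethylsilylmethyl)alk-2-enoates to ring-fused α-methylene lactones.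

Step 13
Reactants: 18 (5S,6R,7S,8S,10S)-5-[(tert-butyldimethylsilyl)oxy]-6,10-dihydroxy-3-oxogermacra-4(15),11(13)-dien-1-yn-12,8-olide
Product: 19 (5S,6R,7R,8S,10S)-5-[(tert-butyldimethylsilyl)oxy]-10-hydroxy-6-(methacryloyloxy)-3-oxogermacra-4(15),11(13)-dien-1-yn-12,8-olide
Conditions: methacrylic anhydride, Et3N, DMAP (cat.), CH2Cl2, 0 °C
Reagents that add atoms: methacrylic anhydride, C=C(C)C(=O)OC(=O)C(C)=C
Why: DMAP-catalysed acylation of the only secondary alcohol; the tertiary C10 hydroxyl is too hindered to react at 0 °C (the C7 descriptor changes by rule only).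

Step 14
Reactants: 19 (5S,6R,7R,8S,10S)-5-[(tert-butyldimethylsilyl)oxy]-10-hydroxy-6-(methacryloyloxy)-3-oxogermacra-4(15),11(13)-dien-1-yn-12,8-olide
Product: 21 (5S,6R,7R,8S,10S)-5-[(tert-butyldimethylsilyl)oxy]-6-(methacryloyloxy)-1-oxo-3,10-epoxygermacra-2,4(15),11(13)-trien-12,8-olide, via macrocyclic diketone 20 (not isolated)
Conditions: (4-CF3C6H4)3PAuCl (5 mol %), AgOTf (5 mol %), H2O (1 equiv), toluene, rt
Reagents that add atoms: water (its oxygen ends on C1; the C3 carbonyl oxygen leaves as water), O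
Why: Gold-catalysed cycloisomerisation of a γ-hydroxy alkynone to a 3(2H)-furanone, run transannularly: monovalent gold adds water across the ynone to the 10-hydroxy-1,3-dione, the C10 hydroxyl closes onto C3 and water is lost, which is the presumed biogenetic hemiketalisation–dehydration and relieves the strain of the ring alkyne; C10 keeps its configuration because its C–O bond is not broken.

Step 15
Reactants: 21 (5S,6R,7R,8S,10S)-5-[(tert-butyldimethylsilyl)oxy]-6-(methacryloyloxy)-1-oxo-3,10-epoxygermacra-2,4(15),11(13)-trien-12,8-olide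
Product: 22 (5S,6R,7R,8S,10S)-5-hydroxy-6-(methacryloyloxy)-1-oxo-3,10-epoxygermacra-2,4(15),11(13)-trien-12,8-olide (CNP0142847.1)
Conditions: HF·pyridine, THF, 0 °C → rt
Reagents that add atoms: none
Why: Acidic fluoride desilylation frees the C5 hydroxyl without base, so the 6-O-methacrylate does not migrate and the Michael acceptors survive.

**Compound list**

1 | 2,2-dimethoxyacetaldehyde | COC(OC)C=O | starting material
2 | 1,1,1,3,3,3-hexafluoropropan-2-yl acrylate | C=CC(=O)OC(C(F)(F)F)C(F)(F)F | starting material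
3 | 1,1,1,3,3,3-hexafluoropropan-2-yl (S)-3-hydroxy-4,4-dimethoxy-2-methylenebutanoate | C=C(C(=O)OC(C(F)(F)F)C(F)(F)F)[C@H](O)C(OC)OC | intermediate
4 | 1,1,1,3,3,3-hexafluoropropan-2-yl (S)-3-[(tert-butyldimethylsilyl)oxy]-4,4-dimethoxy-2-methylenebutanoate | C=C(C(=O)OC(C(F)(F)F)C(F)(F)F)[C@H](O[Si](C)(C)C(C)(C)C)C(OC)OC | intermediate
5 | (S)-3-[(tert-butyldimethylsilyl)oxy]-4,4-dimethoxy-2-methylenebutanoic acid | C=C(C(=O)O)[C@H](O[Si](C)(C)C(C)(C)C)C(OC)OC | intermediate
6 | (Z)-3-methylpent-2-en-4-yn-1-ol | C#C/C(C)=C\CO | starting material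
7 | [(2S,3R)-3-ethynyl-3-methyloxiran-2-yl]methanol | C#C[C@@]1(C)O[C@H]1CO | intermediate
8 | (S)-3-methylpent-4-yne-1,3-diol | C#C[C@@](C)(O)CCO | intermediate
9 | (S)-3-hydroxy-3-methylpent-4-ynal | C#C[C@@](C)(O)CC=O | intermediate
10 | ethyl 2-(bromomethyl)acrylate | C=C(CBr)C(=O)OCC | starting material
11 | ethyl (4R,6S)-4,6-dihydroxy-6-methyl-2-methyleneoct-7-ynoate | C=C(C[C@@H](O)C[C@](C)(O)C#C)C(=O)OCC | intermediate
12 | (R)-5-[(S)-2-hydroxy-2-methylbut-3-yn-1-yl]-3-methylenedihydrofuran-2(3H)-one | C=C1C(=O)O[C@H](C1)C[C@](C)(O)C#C | intermediate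
13 | (S)-3-(bromomethyl)-5-[(S)-2-hydroxy-2-methylbut-3-yn-1-yl]furan-2(5H)-one | O=C1O[C@H](C=C1CBr)C[C@](C)(O)C#C | intermediate
14 | (S)-5-[(S)-2-hydroxy-2-methylbut-3-yn-1-yl]-3-[(trimethylsilyl)methyl]furan-2(5H)-one | O=C1O[C@H](C=C1C[Si](C)(C)C)C[C@](C)(O)C#C | intermediate
15 | (S)-3-[(tert-butyldimethylsilyl)oxy]-4,4-dimethoxy-2-methylenebutanoyl chloride | C=C(C(Cl)=O)[C@H](O[Si](C)(C)C(C)(C)C)C(OC)OC | intermediate
16 | (S)-5-{(2S,7S)-7-[(tert-butyldimethylsilyl)oxy]-2-hydroxy-8,8-dimethoxy-2-methyl-6-methylene-5-oxooct-3-yn-1-yl}-3-[(trimethylsilyl)methyl]furan-2(5H)-one | C=C(C(=O)C#C[C@@](C)(O)C[C@@H]1OC(=O)C(C[Si](C)(C)C)=C1)[C@H](O[Si](C)(C)C(C)(C)C)C(OC)OC | intermediate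
17 | (S)-5-{(2S,7S)-7-[(tert-butyldimethylsilyl)oxy]-2-hydroxy-2-methyl-6-methylene-5,8-dioxooct-3-yn-1-yl}-3-[(trimethylsilyl)methyl]furan-2(5H)-one | C=C(C(=O)C#C[C@@](C)(O)C[C@@H]1OC(=O)C(C[Si](C)(C)C)=C1)[C@H](O[Si](C)(C)C(C)(C)C)C=O | intermediate
18 | (5S,6R,7S,8S,10S)-5-[(tert-butyldimethylsilyl)oxy]-6,10-dihydroxy-3-oxogermacra-4(15),11(13)-dien-1-yn-12,8-olide | O[C@@H]1[C@@H]2C(=C)C(=O)O[C@H]2C[C@](C)(O)C#CC(=O)C(=C)[C@@H]1O[Si](C)(C)C(C)(C)C | intermediate
19 | (5S,6R,7R,8S,10S)-5-[(tert-butyldimethylsilyl)oxy]-10-hydroxy-6-(methacryloyloxy)-3-oxogermacra-4(15),11(13)-dien-1-yn-12,8-olide | C=C(C)C(=O)O[C@@H]1[C@@H]2C(=C)C(=O)O[C@H]2C[C@](C)(O)C#CC(=O)C(=C)[C@@H]1O[Si](C)(C)C(C)(C)C | intermediate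
20 | (5S,6R,7R,8S,10S)-5-[(tert-butyldimethylsilyl)oxy]-10-hydroxy-6-(methacryloyloxy)-1,3-dioxogermacra-4(15),11(13)-dien-12,8-olide | C=C(C)C(=O)O[C@@H]1[C@@H]2C(=C)C(=O)O[C@H]2C[C@](C)(O)C(=O)CC(=O)C(=C)[C@@H]1O[Si](C)(C)C(C)(C)C | intermediate
21 | (5S,6R,7R,8S,10S)-5-[(tert-butyldimethylsilyl)oxy]-6-(methacryloyloxy)-1-oxo-3,10-epoxygermacra-2,4(15),11(13)-trien-12,8-olide | C=C(C)C(=O)O[C@@H]1[C@@H]2C(=C)C(=O)O[C@H]2C[C@]2(C)OC(=CC2=O)C(=C)[C@@H]1O[Si](C)(C)C(C)(C)C | intermediate
22 | (5S,6R,7R,8S,10S)-5-hydroxy-6-(methacryloyloxy)-1-oxo-3,10-epoxygermacra-2,4(15),11(13)-trien-12,8-olide | C=C(C)C(=O)O[C@@H]1[C@@H]2C(=C)C(=O)O[C@H]2C[C@]2(C)OC(=CC2=O)C(=C)[C@@H]1O | target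

**Step count**

Total steps: 15. Longest linear sequence: 12 (steps 4–9, then 10–15).

**Three steps most likely to fail**

Step 12 (ring closure). The allylsilane is electron-poor, the ynone could take a competing conjugate addition, and the C6 configuration rests on an open transition state in a ring-forming step. Fallback: setting out from 17, the allylsilane is bromodesilylated with NBS (SE2′) to the allylic bromide aldehyde F1. In powder in THF/aqueous NH4Cl then closes the ring by a Barbier allylation through a chair transition state. This is expected to give the 6-epi alcohol F2, which a Mitsunobu esterification with methacrylic acid (PPh3, DIAD) inverts and acylates in one operation, coming back to the route at 19. If 18 itself is formed, step 13 follows as written.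

Step 8 (radical bromination). Bromine may go to C7 instead of C13, and the alkyne may react. Fallback: setting out from 12, a Schenck ene reaction with singlet oxygen (O2, tetraphenylporphyrin, light) moves the double bond into the ring and gives the allylic hydroperoxide F3. PPh3 reduces it to the hydroxymethyl butenolide F4, and CBr4/PPh3 comes back to the route at 13.

Step 14 (transannular furanone formation). Hydration of the ring alkyne may be slow or may go with the wrong regiochemistry, and cationic gold may touch the other π-systems. Fallback: setting out from 16, the furanone is made before the carbocycle. The same gold catalyst converts the open-chain hydroxy ynone to the furanone acetal F5, CF3CO2H/H2O gives the furanone aldehyde F6, and BF3·OEt2 closes the ring to the macrocyclic furanone alcohol F7. Acylation with methacrylic anhydride comes back to the route at 21.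

**Further compounds**

F1 | step 12 | (S)-4-bromo-5-{(2S,7S)-7-[(tert-butyldimethylsilyl)oxy]-2-hydroxy-2-methyl-6-methylene-5,8-dioxooct-3-yn-1-yl}-3-methylenedihydrofuran-2(3H)-one (both C–Br epimers) | C=C(C(=O)C#C[C@@](C)(O)C[C@@H]1OC(=O)C(=C)C1Br)[C@H](O[Si](C)(C)C(C)(C)C)C=O
F2 | step 12 | (5S,6S,7S,8S,10S)-5-[(tert-butyldimethylsilyl)oxy]-6,10-dihydroxy-3-oxogermacra-4(15),11(13)-dien-1-yn-12,8-olide | O[C@H]1[C@@H]2C(=C)C(=O)O[C@H]2C[C@](C)(O)C#CC(=O)C(=C)[C@@H]1O[Si](C)(C)C(C)(C)C
F3 | step 8 | (S)-3-(hydroperoxymethyl)-5-[(S)-2-hydroxy-2-methylbut-3-yn-1-yl]furan-2(5H)-one | O=C1O[C@H](C=C1COO)C[C@](C)(O)C#C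
F4 | step 8 | (S)-3-(hydroxymethyl)-5-[(S)-2-hydroxy-2-methylbut-3-yn-1-yl]furan-2(5H)-one | O=C1O[C@H](C=C1CO)C[C@](C)(O)C#C
F5 | step 14 | (S)-5-{[(S)-5-{(S)-3-[(tert-butyldimethylsilyl)oxy]-4,4-dimethoxybut-1-en-2-yl}-2-methyl-3-oxo-2,3-dihydrofuran-2-yl]methyl}-3-[(trimethylsilyl)methyl]furan-2(5H)-one | C=C(C1=CC(=O)[C@](C)(C[C@@H]2OC(=O)C(C[Si](C)(C)C)=C2)O1)[C@H](O[Si](C)(C)C(C)(C)C)C(OC)OC
F6 | step 14 | (S)-2-[(tert-butyldimethylsilyl)oxy]-3-[(S)-5-methyl-4-oxo-5-({(S)-5-oxo-4-[(trimethylsilyl)methyl]-2,5-dihydrofuran-2-yl}methyl)-4,5-dihydrofuran-2-yl]but-3-enal | C=C(C1=CC(=O)[C@](C)(C[C@@H]2OC(=O)C(C[Si](C)(C)C)=C2)O1)[C@H](O[Si](C)(C)C(C)(C)C)C=O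
F7 | step 14 | (5S,6R,7S,8S,10S)-5-[(tert-butyldimethylsilyl)oxy]-6-hydroxy-1-oxo-3,10-epoxygermacra-2,4(15),11(13)-trien-12,8-olide | O[C@@H]1[C@@H]2C(=C)C(=O)O[C@H]2C[C@]2(C)OC(=CC2=O)C(=C)[C@@H]1O[Si](C)(C)C(C)(C)C
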